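**Assumption:** in step 4 the (S)-tryptophan-derived oxazaborolidinone is taken to deliver the dienolate to the Re face of aldehyde 4; if the sense is the opposite, the (R)-tryptophan catalyst is used and nothing else changes.

**Skeleton labels used in the text (they follow the target SMILES):** C1 = CH–O-angelate, C2 = CH–O-isovalerate, C3 = CH–OH, C4 = quaternary C–Me, C5 = CH next to C=O, C6 = C=O, C7 = CH=, C8 = C(Me)=, C9 and C10 = the other two cyclobutane CH, C11 = CMe2.

## Retrosynthetic overview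

1. The C2 isovalerate comes from selective acylation of a cis-C2,C3-diol; the diol comes from OsO4 on a C2=C3 cycloheptene, anti to the C1 angelate.
2. The cyclohexenone is opened at C6–C7: intramolecular carbonyl-ene reaction of a C5 aldehyde with a C9 isopropenyl group, then oxidation and conjugation; C6 comes from one-carbon homologation of a cyclobutanone.
3. Key disconnection: cyclobutanone and seven-membered ring are opened together (C5–C10 and C4–C9) to an acyclic methyl(vinyl)ketene carrying an (E)-1,3-diene, i.e. a bridged intramolecular ketene–diene [2+2].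
4. The ketene precursor, a (2E)-2-methylenoic acid, comes from an asymmetric vinylogous Mukaiyama aldol (sets C1) of a tiglate dienolate with 2,2,5-trimethylhexa-3,5-dienal, itself an HWE product.
5. Ring order: cyclobutane + cycloheptene in one operation, then the cyclohexenone.

## Route

Step 1
Reactants: 1 methyl 2,2-dimethyl-3-oxopropanoate; 2 diethyl (2-methylprop-2-en-1-yl)phosphonate
Product: 3 methyl (3E)-2,2,5-trimethylhexa-3,5-dienoate
Conditions: 2, n-BuLi, THF, −78 °C; then 1, −78 °C → rt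
Reagents that add atoms: none
Why: Horner–Wadsworth–Emmons olefination of the non-enolisable aldehyde with the α-lithiated allylic phosphonate gives the (E)-1,3-diene (C10=C9–C8=C7), the hindered ester being untouched at −78 °C.

Step 2
Reactants: 3 methyl (3E)-2,2,5-trimethylhexa-3,5-dienoate
Product: 4 (3E)-2,2,5-trimethylhexa-3,5-dienal
Conditions: DIBAL-H (1.05 equiv), CH2Cl2, −78 °C; Rochelle salt work-up
Reagents that add atoms: none
Why: DIBAL-H partial reduction, because the aluminium hemiacetal of the α-quaternary ester is stable at −78 °C and gives the aldehyde only on work-up.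

Step 3
Reactants: 5 methyl (2E)-2-methylbut-2-enoate (methyl tiglate)
Product: 6 tert-butyl{[(1Z)-1-methoxy-2-methylbuta-1,3-dien-1-yl]oxy}dimethylsilane
Conditions: LDA, DMPU, THF, −78 °C; then TBSCl, −78 °C → rt
Reagents that add atoms: tert-butyldimethylsilyl chloride, CC(C)(C)[Si](C)(C)Cl
Why: kinetic γ-deprotonation and O-silylation give the silyl dienolate, whose ketene-acetal geometry is lost in step 4 and need not be uniform.

Step 4
Reactants: 4 (3E)-2,2,5-trimethylhexa-3,5-dienal; 6 tert-butyl{[(1Z)-1-methoxy-2-methylbuta-1,3-dien-1-yl]oxy}dimethylsilane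
Product: 7 methyl (2E,5R,7E)-5-hydroxy-2,6,6,9-tetramethyldeca-2,7,9-trienoate
Conditions: (S)-N-tosyltryptophan-derived B-phenyl-1,3,2-oxazaborolidin-5-one (0.5 equiv), i-PrOH (1.2 equiv), EtCN, −78 °C
Reagents that add atoms: none
Why: asymmetric vinylogous Mukaiyama aldol reaction in which the boron Lewis acid activates the aldehyde and the dienolate attacks through its γ-carbon (C2) on the Re face, setting C1 (5R here, 1S in the target) and giving the (E)-enoate.

Step 5
Reactants: 7 methyl (2E,5R,7E)-5-hydroxy-2,6,6,9-tetramethyldeca-2,7,9-trienoate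
Product: 8 methyl (2E,5R,7E)-5-[(tert-butyldimethylsilyl)oxy]-2,6,6,9-tetramethyldeca-2,7,9-trienoate
Conditions: TBSOTf, 2,6-lutidine, CH2Cl2, 0 °C
Reagents that add atoms: tert-butyldimethylsilyl triflate, CC(C)(C)[Si](C)(C)OS(=O)(=O)C(F)(F)F
Why: silylation of the hindered neopentylic alcohol with the reactive silyl triflate, which protects C1–OH through the acid chloride, ketene and organometallic steps.

Step 6
Reactants: 8 methyl (2E,5R,7E)-5-[(tert-butyldimethylsilyl)oxy]-2,6,6,9-tetramethyldeca-2,7,9-trienoate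
Product: 9 (2E,5R,7E)-5-[(tert-butyldimethylsilyl)oxy]-2,6,6,9-tetramethyldeca-2,7,9-trienoic acid
Conditions: LiOH·H2O, THF/MeOH/H2O, 40 °C; cold 1 M HCl to pH 3–4
Reagents that add atoms: lithium hydroxide, [Li+].[OH-]
Why: ester saponification, which leaves the silyl ether, the diene and the C1 centre untouched.

Step 7
Reactants: 9 (2E,5R,7E)-5-[(tert-butyldimethylsilyl)oxy]-2,6,6,9-tetramethyldeca-2,7,9-trienoic acid
Product: 12 (1R,4R,6R,8R)-4-[(tert-butyldimethylsilyl)oxy]-1,5,5-trimethyl-8-(prop-1-en-2-yl)bicyclo[4.1.1]oct-2-en-7-one, via acid chloride 10 (not isolated), via vinylketene 11 (not isolated)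
Conditions: (COCl)2, DMF (cat.), CH2Cl2, 0 °C → rt, evaporate; then syringe-pump addition to Et3N (5 equiv), toluene, reflux, 0.005 M; chromatography removes the minor C1-epimeric cycloadduct
Reagents that add atoms: none
Why: Proposed new method: γ-deprotonation of the enoyl chloride gives methyl(vinyl)ketene 11 (the isomers at the new C2=C3 bond equilibrate by reversible HCl addition and only the Z isomer can cyclise), its electrophilic carbonyl carbon C5 bonds to the tethered diene terminus C10 so that the developing positive charge is allylic (C9–C8–C7) and the ketene α-carbon C4 then closes on C9, a bridged (type II) intramolecular ketene–alkene [2+2] that forms the cycloheptene and the cyclobutanone in one operation; the (E)-diene geometry is transferred suprafacially (isopropenyl on C9 trans to C11 on C10), C4 and C10 are fixed by the bridge, and the sense relative to C1 is expected (modestly, about 3–4:1) to follow from the exo OTBS group leaving the C1–H under the flat carbonyl bridge and not under the C9–H bridge; the closest known reaction is the vinylketene–alkene cycloaddition of enoyl chlorides with Et3N that gives bicyclo[3.1.1]heptenones of the chrysanthenone type (three-atom tether, trisubstituted alkene).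

Step 8
Reactants: 12 (1R,4R,6R,8R)-4-[(tert-butyldimethylsilyl)oxy]-1,5,5-trimethyl-8-(prop-1-en-2-yl)bicyclo[4.1.1]oct-2-en-7-one
Product: 14 (1R,4R,6S,7R,8R)-4-[(tert-butyldimethylsilyl)oxy]-1,5,5-trimethyl-8-(prop-1-en-2-yl)bicyclo[4.1.1]oct-2-ene-7-carbaldehyde, via enol ether 13 (not isolated)
Conditions: Ph3P(CH2OMe)Cl, KHMDS, THF, 0 → 50 °C; then 2 M aq HCl, THF, rt; then K2CO3 (cat.), MeOH, rt
Reagents that add atoms: (methoxymethyl)triphenylphosphonium chloride, COC[P+](c1ccccc1)(c1ccccc1)c1ccccc1.[Cl-]; water, O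
Why: Wittig methoxymethylenation of the non-enolisable cyclobutanone and enol ether hydrolysis add C6, and C5 is set by thermodynamic equilibration through the enol, the formyl group going anti to the four-carbon bridge because the syn position is blocked by a C11 methyl group.

Step 9
Reactants: 14 (1R,4R,6S,7R,8R)-4-[(tert-butyldimethylsilyl)oxy]-1,5,5-trimethyl-8-(prop-1-en-2-yl)bicyclo[4.1.1]oct-2-ene-7-carbaldehyde
Product: 15 (1R,2R,5R,7S,8R)-5-[(tert-butyldimethylsilyl)oxy]-2,6,6-trimethyl-11-methylidenetricyclo[5.4.0.0^{2,8}]undec-3-en-9-ol (mixture of C6 carbinol epimers)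
Conditions: Me2AlCl (2 equiv), CH2Cl2, −78 → −20 °C
Reagents that add atoms: none
Why: Lewis-acid-promoted intramolecular carbonyl-ene reaction, possible because the C5 aldehyde and the C9 isopropenyl group are held 1,3-cis on the cyclobutane so that C6–C7 closes the six-membered ring while a methyl hydrogen goes to oxygen; the new carbinol centre is removed in step 10.

Step 10
Reactants: 15 (1R,2R,5R,7S,8R)-5-[(tert-butyldimethylsilyl)oxy]-2,6,6-trimethyl-11-methylidenetricyclo[5.4.0.0^{2,8}]undec-3-en-9-ol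
Product: 17 (1R,2R,5R,7S,8R)-5-[(tert-butyldimethylsilyl)oxy]-2,6,6,11-tetramethyltricyclo[5.4.0.0^{2,8}]undeca-3,10-dien-9-one, via β,γ-enone 16 (not isolated)
Conditions: Dess–Martin periodinane, CH2Cl2, rt; then DBU (0.2 equiv), rt
Reagents that add atoms: none
Why: Dess–Martin oxidation gives the β,γ-unsaturated ketone and base moves the exocyclic alkene into conjugation (C7=C8), the only direction open because C5 is a bridgehead.

Step 11
Reactants: 17 (1R,2R,5R,7S,8R)-5-[(tert-butyldimethylsilyl)oxy]-2,6,6,11-tetramethyltricyclo[5.4.0.0^{2,8}]undeca-3,10-dien-9-one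
Product: 18 (1R,2R,5R,7S,8R)-5-hydroxy-2,6,6,11-tetramethyltricyclo[5.4.0.0^{2,8}]undeca-3,10-dien-9-one
Conditions: TBAF, THF, 0 → 40 °C
Reagents that add atoms: none
Why: fluoride-mediated desilylation frees C1–OH as the only hydroxyl group in the molecule.

Step 12
Reactants: 18 (1R,2R,5R,7S,8R)-5-hydroxy-2,6,6,11-tetramethyltricyclo[5.4.0.0^{2,8}]undeca-3,10-dien-9-one; 19 (2Z)-2-methylbut-2-enoic acid (angelic acid)
Product: 21 (1R,2R,5R,7S,8R)-2,6,6,11-tetramethyl-9-oxotricyclo[5.4.0.0^{2,8}]undeca-3,10-dien-5-yl (2Z)-2-methylbut-2-enoate, via mixed anhydride 20 (not isolated)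
Conditions: 19, 2,4,6-trichlorobenzoyl chloride, Et3N, toluene, rt; then 18, 80 °C
Reagents that add atoms: none
Why: Yamaguchi-type esterification through the mixed anhydride without DMAP acylates the hindered C1–OH and keeps the (Z)-alkene of the angelate.

Step 13
Reactants: 21 (1R,2R,5R,7S,8R)-2,6,6,11-tetramethyl-9-oxotricyclo[5.4.0.0^{2,8}]undeca-3,10-dien-5-yl (2Z)-2-methylbut-2-enoate
Product: 22 (1R,2R,3S,4S,5S,7S,8R)-3,4-dihydroxy-2,6,6,11-tetramethyl-9-oxotricyclo[5.4.0.0^{2,8}]undec-10-en-5-yl (2Z)-2-methylbut-2-enoate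
Conditions: OsO4 (5 mol%), NMO (1.3 equiv), acetone/H2O, 0 °C → rt, stopped at full conversion of 21
Reagents that add atoms: osmium tetroxide, O=[Os](=O)(=O)=O; N-methylmorpholine N-oxide, C[N+]1([O-])CCOCC1; water, O
Why: Upjohn dihydroxylation, in which OsO4 adds suprafacially to the only electron-rich alkene (C2=C3; the enone and angelate alkenes are trisubstituted and electron-poor) on the face anti to the allylic C1 ester (Kishi's rule), setting C2 and C3 cis to each other and trans to C1–O.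

Step 14
Reactants: 22 (1R,2R,3S,4S,5S,7S,8R)-3,4-dihydroxy-2,6,6,11-tetramethyl-9-oxotricyclo[5.4.0.0^{2,8}]undec-10-en-5-yl (2Z)-2-methylbut-2-enoate; 23 3-methylbutanoic anhydride (isovaleric anhydride)
Product: 24 (1R,2R,3S,4S,5S,7S,8R)-3-hydroxy-2,6,6,11-tetramethyl-5-{[(2Z)-2-methylbut-2-enoyl]oxy}-9-oxotricyclo[5.4.0.0^{2,8}]undec-10-en-4-yl 3-methylbutanoate (CNP0128158.1)
Conditions: 23 (1.1 equiv), pyridine, DMAP (cat.), CH2Cl2, −20 °C
Reagents that add atoms: none
Why: regioselective acylation of the less hindered C2–OH, the C3–OH being neopentylic (next to quaternary C4, under the cage) and staying free.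

## Compound list

1 | methyl 2,2-dimethyl-3-oxopropanoate | COC(=O)C(C)(C)C=O | starting material
2 | diethyl (2-methylprop-2-en-1-yl)phosphonate | CCOP(=O)(CC(C)=C)OCC | starting material
3 | methyl (3E)-2,2,5-trimethylhexa-3,5-dienoate | COC(=O)C(C)(C)/C=C/C(C)=C | intermediate
4 | (3E)-2,2,5-trimethylhexa-3,5-dienal | O=CC(C)(C)/C=C/C(C)=C | intermediate
5 | methyl (2E)-2-methylbut-2-enoate (methyl tiglate) | C/C=C(\C)C(=O)OC | starting material
6 | tert-butyl{[(1Z)-1-methoxy-2-methylbuta-1,3-dien-1-yl]oxy}dimethylsilane | C=C/C(C)=C(/OC)O[Si](C)(C)C(C)(C)C | intermediate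
7 | methyl (2E,5R,7E)-5-hydroxy-2,6,6,9-tetramethyldeca-2,7,9-trienoate | COC(=O)/C(C)=C/C[C@@H](O)C(C)(C)/C=C/C(C)=C | intermediate
8 | methyl (2E,5R,7E)-5-[(tert-butyldimethylsilyl)oxy]-2,6,6,9-tetramethyldeca-2,7,9-trienoate | COC(=O)/C(C)=C/C[C@@H](O[Si](C)(C)C(C)(C)C)C(C)(C)/C=C/C(C)=C | intermediate
9 | (2E,5R,7E)-5-[(tert-butyldimethylsilyl)oxy]-2,6,6,9-tetramethyldeca-2,7,9-trienoic acid | OC(=O)/C(C)=C/C[C@@H](O[Si](C)(C)C(C)(C)C)C(C)(C)/C=C/C(C)=C | intermediate
10 | (2E,5R,7E)-5-[(tert-butyldimethylsilyl)oxy]-2,6,6,9-tetramethyldeca-2,7,9-trienoyl chloride | ClC(=O)/C(C)=C/C[C@@H](O[Si](C)(C)C(C)(C)C)C(C)(C)/C=C/C(C)=C | intermediate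
11 | (3Z,5R,7E)-5-[(tert-butyldimethylsilyl)oxy]-2,6,6,9-tetramethyldeca-1,3,7,9-tetraen-1-one (vinylketene) | O=C=C(C)/C=C\[C@@H](O[Si](C)(C)C(C)(C)C)C(C)(C)/C=C/C(C)=C | intermediate
12 | (1R,4R,6R,8R)-4-[(tert-butyldimethylsilyl)oxy]-1,5,5-trimethyl-8-(prop-1-en-2-yl)bicyclo[4.1.1]oct-2-en-7-one | CC(C)(C)[Si](C)(C)O[C@@H]1C=C[C@@]2(C)C(=O)[C@H]([C@@H]2C(C)=C)C1(C)C | intermediate
13 | 7-(methoxymethylidene) analogue of 12 (enol ether, E/Z mixture at the new C=C) | CC(C)(C)[Si](C)(C)O[C@@H]1C=C[C@@]2(C)C(=COC)[C@H]([C@@H]2C(C)=C)C1(C)C | intermediate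
14 | (1R,4R,6S,7R,8R)-4-[(tert-butyldimethylsilyl)oxy]-1,5,5-trimethyl-8-(prop-1-en-2-yl)bicyclo[4.1.1]oct-2-ene-7-carbaldehyde | CC(C)(C)[Si](C)(C)O[C@@H]1C=C[C@@]2(C)[C@H](C=O)[C@H]([C@@H]2C(C)=C)C1(C)C | intermediate
15 | (1R,2R,5R,7S,8R)-5-[(tert-butyldimethylsilyl)oxy]-2,6,6-trimethyl-11-methylidenetricyclo[5.4.0.0^{2,8}]undec-3-en-9-ol (carbinol epimers) | CC(C)(C)[Si](C)(C)O[C@@H]1C=C[C@@]2(C)[C@@H]3C(O)CC(=C)[C@H]2[C@@H]3C1(C)C | intermediate
16 | (1R,2R,5R,7S,8R)-5-[(tert-butyldimethylsilyl)oxy]-2,6,6-trimethyl-11-methylidenetricyclo[5.4.0.0^{2,8}]undec-3-en-9-one | CC(C)(C)[Si](C)(C)O[C@@H]1C=C[C@@]2(C)[C@@H]3C(=O)CC(=C)[C@H]2[C@@H]3C1(C)C | intermediate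
17 | (1R,2R,5R,7S,8R)-5-[(tert-butyldimethylsilyl)oxy]-2,6,6,11-tetramethyltricyclo[5.4.0.0^{2,8}]undeca-3,10-dien-9-one | CC(C)(C)[Si](C)(C)O[C@@H]1C=C[C@@]2(C)[C@@H]3C(=O)C=C(C)[C@H]2[C@@H]3C1(C)C | intermediate
18 | (1R,2R,5R,7S,8R)-5-hydroxy-2,6,6,11-tetramethyltricyclo[5.4.0.0^{2,8}]undeca-3,10-dien-9-one | O[C@@H]1C=C[C@@]2(C)[C@@H]3C(=O)C=C(C)[C@H]2[C@@H]3C1(C)C | intermediate
19 | (2Z)-2-methylbut-2-enoic acid (angelic acid) | C/C=C(/C)C(=O)O | starting material
20 | (2Z)-2-methylbut-2-enoic 2,4,6-trichlorobenzoic anhydride | C/C=C(/C)C(=O)OC(=O)c1c(Cl)cc(Cl)cc1Cl | intermediate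
21 | (1R,2R,5R,7S,8R)-2,6,6,11-tetramethyl-9-oxotricyclo[5.4.0.0^{2,8}]undeca-3,10-dien-5-yl (2Z)-2-methylbut-2-enoate | C/C=C(/C)C(=O)O[C@@H]1C=C[C@@]2(C)[C@@H]3C(=O)C=C(C)[C@H]2[C@@H]3C1(C)C | intermediate
22 | (1R,2R,3S,4S,5S,7S,8R)-3,4-dihydroxy-2,6,6,11-tetramethyl-9-oxotricyclo[5.4.0.0^{2,8}]undec-10-en-5-yl (2Z)-2-methylbut-2-enoate | C/C=C(/C)C(=O)O[C@@H]1[C@@H](O)[C@@H](O)[C@@]2(C)[C@@H]3C(=O)C=C(C)[C@H]2[C@@H]3C1(C)C | intermediate
23 | 3-methylbutanoic anhydride (isovaleric anhydride) | CC(C)CC(=O)OC(=O)CC(C)C | starting material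
24 | (1R,2R,3S,4S,5S,7S,8R)-3-hydroxy-2,6,6,11-tetramethyl-5-{[(2Z)-2-methylbut-2-enoyl]oxy}-9-oxotricyclo[5.4.0.0^{2,8}]undec-10-en-4-yl 3-methylbutanoate | C/C=C(/C)C(=O)O[C@@H]1[C@@H](OC(=O)CC(C)C)[C@@H](O)[C@@]2(C)[C@@H]3C(=O)C=C(C)[C@H]2[C@@H]3C1(C)C | target

## Step count and risks

Total step count: 14. Longest linear sequence: 13 (steps 1, 2, 4–14; step 3 is a one-step side branch).

**Most likely to fail, 1: step 7 (bridged ketene–diene cycloaddition).** The seven-membered closure has no direct precedent, ketene dimerisation and a [1,5]-H shift of the Z-vinylketene compete, and induction from C1 is only modest. The fallback replaces the neutral ketene by a keteniminium cation and sets out from acid 9. Amide coupling with dimethylamine (EDC, HOBt) gives (2E,5R,7E)-5-[(tert-butyldimethylsilyl)oxy]-N,N,2,6,6,9-hexamethyldeca-2,7,9-trienamide F4. Tf2O and 2,4,6-collidine in 1,2-dichloroethane (rt → 80 °C) turn it, by O-triflation and γ-deprotonation, into a vinylketeniminium ion. This much stronger electrophile closes in the same bridged sense at lower temperature to the N,N-dimethyliminium triflate of ketone 12 F5. Aqueous NaHCO3 hydrolyses it, and the route is rejoined at 12.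

**Most likely to fail, 2: step 4 (vinylogous aldol on a neopentylic aldehyde).** Rate and ee are uncertain for an α-quaternary aldehyde. The fallback builds the same carbon chain in two stages and sets out from aldehyde 4. A catalytic asymmetric acetate Mukaiyama aldol (1-methoxy-1-(trimethylsilyloxy)ethene, Ti(IV)–BINOL Schiff-base catalyst chosen for Re-face attack, desilylating work-up) gives methyl (3R,5E)-3-hydroxy-4,4,7-trimethylocta-5,7-dienoate F1. TBSOTf/2,6-lutidine gives methyl (3R,5E)-3-[(tert-butyldimethylsilyl)oxy]-4,4,7-trimethylocta-5,7-dienoate F2. DIBAL-H at −78 °C gives (3R,5E)-3-[(tert-butyldimethylsilyl)oxy]-4,4,7-trimethylocta-5,7-dienal F3. Wittig reaction with methyl 2-(triphenylphosphoranylidene)propanoate then gives the (E)-enoate, and the route is rejoined at 8.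

**Most likely to fail, 3: step 13 (dihydroxylation with the angelate in place).** OsO4 may also attack the angelate alkene, and the face selectivity rests on one allylic ester. The fallback dihydroxylates before the angelate is introduced and carries the diol through as an acetonide; it sets out from silyl ether 17. OsO4/NMO gives (1R,2R,3S,4S,5S,7S,8R)-5-[(tert-butyldimethylsilyl)oxy]-3,4-dihydroxy-2,6,6,11-tetramethyltricyclo[5.4.0.0^{2,8}]undec-10-en-9-one F6, anti to the bulky OTBS group. 2,2-Dimethoxypropane/PPTS gives the C2,C3-O-isopropylidene derivative of that diol F7. TBAF gives the C1 alcohol of the acetonide F8. Yamaguchi angeloylation as in step 12 gives the C1 angelate of the acetonide F9. 80% aqueous AcOH at 40 °C removes the acetonide, and the route is rejoined at diol 22.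

Further compounds

F1 | step 4 | methyl (3R,5E)-3-hydroxy-4,4,7-trimethylocta-5,7-dienoate | COC(=O)C[C@@H](O)C(C)(C)/C=C/C(C)=C
F2 | step 4 | methyl (3R,5E)-3-[(tert-butyldimethylsilyl)oxy]-4,4,7-trimethylocta-5,7-dienoate | COC(=O)C[C@@H](O[Si](C)(C)C(C)(C)C)C(C)(C)/C=C/C(C)=C
F3 | step 4 | (3R,5E)-3-[(tert-butyldimethylsilyl)oxy]-4,4,7-trimethylocta-5,7-dienal | O=CC[C@@H](O[Si](C)(C)C(C)(C)C)C(C)(C)/C=C/C(C)=C
F4 | step 7 | (2E,5R,7E)-5-[(tert-butyldimethylsilyl)oxy]-N,N,2,6,6,9-hexamethyldeca-2,7,9-trienamide | CN(C)C(=O)/C(C)=C/C[C@@H](O[Si](C)(C)C(C)(C)C)C(C)(C)/C=C/C(C)=C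
F5 | step 7 | N,N-dimethyliminium triflate of ketone 12 | CC(C)(C)[Si](C)(C)O[C@@H]1C=C[C@@]2(C)C(=[N+](C)C)[C@H]([C@@H]2C(C)=C)C1(C)C.[O-]S(=O)(=O)C(F)(F)F
F6 | step 13 | (1R,2R,3S,4S,5S,7S,8R)-5-[(tert-butyldimethylsilyl)oxy]-3,4-dihydroxy-2,6,6,11-tetramethyltricyclo[5.4.0.0^{2,8}]undec-10-en-9-one | CC(C)(C)[Si](C)(C)O[C@@H]1[C@@H](O)[C@@H](O)[C@@]2(C)[C@@H]3C(=O)C=C(C)[C@H]2[C@@H]3C1(C)C
F7 | step 13 | C2,C3-O-isopropylidene derivative of F6 | CC(C)(C)[Si](C)(C)O[C@@H]1[C@H]5OC(C)(C)O[C@H]5[C@@]2(C)[C@@H]3C(=O)C=C(C)[C@H]2[C@@H]3C1(C)C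
F8 | step 13 | C1 alcohol of the acetonide (F7 without the silyl group) | O[C@@H]1[C@H]5OC(C)(C)O[C@H]5[C@@]2(C)[C@@H]3C(=O)C=C(C)[C@H]2[C@@H]3C1(C)C
F9 | step 13 | C1 (2Z)-2-methylbut-2-enoate of the acetonide (acetonide of 22) | C/C=C(/C)C(=O)O[C@@H]1[C@H]5OC(C)(C)O[C@H]5[C@@]2(C)[C@@H]3C(=O)C=C(C)[C@H]2[C@@H]3C1(C)C
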